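**Retrosynthetic overview**

1. Feature: the quaternary stereocentre C4a (chromene numbering) carries a prenyl group and lies between the C5 carbonyl and the enol-ether carbon C8a of a cyclohexadienone fused to a 2,2-dimethyl-2H-pyran (O1–C2–C3=C4–C4a–C8a). C4a is therefore a former aromatic carbon ortho to the ether oxygen of an acylphloroglucinol.
2. Disconnection 1 (last step, the only ring formed): C4–C4a, by catalytic enantioselective dearomatizing 6-endo hydroarylation of the O-tethered alkyne of aryl 1,1-dimethylpropargyl ether 8, whose two prenyl-bearing ortho carbons are homotopic.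
3. Disconnection 2: O1–C2, ether 8 from deoxyhumulone 6 and 3-chloro-3-methylbut-1-yne 7 by copper-catalysed etherification of the 4-hydroxyl.
4. Disconnections 3 and 4: the two aryl–prenyl bonds (6 from 3 and prenyl bromide 4) and the aryl–acyl bond (3 from phloroglucinol 1 and isovaleryl chloride 2).
5. Ring order: the carbocycle is the phloroglucinol ring from the start; the pyran closes last, in the step that breaks aromaticity and sets C4a.

Key step: step 4

**Remarks on the chemistry**

- The target is an enolized β-triketone and is drawn as one of its rapidly interconverting tautomers; all are treated as the same compound.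
- The configuration at C4a in the target SMILES is (R).
- The sense of induction of the chiral gold catalyst cannot be predicted. The ligand antipode that is found to give the (4aR) product is the one to be used.
- Catalyst-bound species of the gold cycle are described in words and are not numbered.

**Route**

Step 1
Reactants: 1 phloroglucinol; 2 isovaleryl chloride
Product: 3 phlorisovalerophenone, 3-methyl-1-(2,4,6-trihydroxyphenyl)butan-1-one
Conditions: AlCl3 (3 equiv), PhNO2/CH2Cl2, 0 °C to 50 °C; then ice/aq. HCl
Reagents that add atoms: none
Why: Friedel–Crafts C-acylation of the symmetric, strongly activated triol should stop at the mono-ketone, because the first acyl group deactivates the ring and holds the Lewis acid in a chelate.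

Step 2
Reactants: 3 phlorisovalerophenone; 4 prenyl bromide (2.1 equiv)
Product: 6 deoxyhumulone (3-methyl-1-[2,4,6-trihydroxy-3,5-bis(3-methylbut-2-enyl)phenyl]butan-1-one), via mono-C-prenyl phlorisovalerophenone 5 (not isolated)
Conditions: 10% aq. KOH, 0 °C, Ar; then cold dilute HCl; product kept under Ar
Reagents that add atoms: none
Why: Base-mediated C-alkylation of the ambident phloroglucinolate (SN2 at the primary allylic bromide) should take place at the two free ring carbons one after the other, since in water the phenolate oxygens are hydrogen-bonded, while two equivalents at 0 °C hold back the third, dearomatizing alkylation.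

Step 3
Reactants: 6 deoxyhumulone; 7 3-chloro-3-methylbut-1-yne (1.3 equiv)
Product: 8 1-[2,6-dihydroxy-4-(2-methylbut-3-yn-2-yloxy)-3,5-bis(3-methylbut-2-enyl)phenyl]-3-methylbutan-1-one
Conditions: CuCl2·2H2O (0.5 mol %), DBU (1.2 equiv), degassed MeCN, 0 °C, Ar; cold work-up, used without delay
Reagents that add atoms: none
Why: Copper-catalysed propargylic etherification of a phenol (through a copper acetylide/allenylidene) should occur at the 4-hydroxyl, which is the most acidic one (para to the acyl group) and is not held by the ketone, so one equivalent of base gives the 4-phenoxide, which adds through oxygen to the tertiary carbon while C-alkylation would have to join two fully substituted carbons.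

Step 4
Reactants: 8 1-[2,6-dihydroxy-4-(2-methylbut-3-yn-2-yloxy)-3,5-bis(3-methylbut-2-enyl)phenyl]-3-methylbutan-1-one
Product: 9 (4aR)-7-hydroxy-2,2-dimethyl-6-(3-methylbutanoyl)-4a,8-bis(3-methylbut-2-enyl)-2H-chromen-5(4aH)-one (CNP0111062.1)
Conditions: DTBM-SEGPHOS(AuCl)2 (2.5 mol %, enantiomer giving the 4aR product), AgNTf2 (5 mol %), 4 Å MS, toluene, −20 °C; chromatography on acid-washed silica, then crystallization to raise the enantiomeric purity if needed
Reagents that add atoms: none
Why: Proposed new method: the cationic gold(I) centre binds the terminal alkyne of 8, a prenyl-bearing ortho carbon of the ring (C3 or C5 of the phenyl ketone, ortho or para to all three ring oxygens) attacks the terminal alkyne carbon, the resulting arenium ion has no ring hydrogen to lose and instead gives up the proton of the neighbouring hydroxyl to become the C5 ketone, and protodeauration of the vinyl-gold by that proton leaves the C3=C4 alkene and frees the catalyst. The closest known reactions are the gold(I)-catalysed hydroarylation of aryl propargyl ethers to 2H-chromenes and the gold-catalysed dearomatization of 1-substituted 2-naphthols and of phenols by tethered alkynes; a gold-assisted propargyl Claisen shift to an allenyl dienone followed by 6-endo hydroalkoxylation would arrive at the same product. The one ring that closes, the 2,2-dimethyl-2H-pyran, does so by 6-endo-dig C–C bond formation (C4–C4a), preferred over 5-exo-dig closure because the alkyne is terminal, the gem-dimethyl group folds the tether toward the ring and the 5-exo product would be a strained dihydrobenzofuran-type ring with an exocyclic methylene next to the quaternary carbon. C4a is the only new stereocentre and is set under catalyst control: the two ortho carbons are homotopic, since the ketone hydrogen bond changes over quickly between the 2- and 6-hydroxyls, and the axially chiral digold bisphosphine with its bulky 3,5-di-tert-butyl-4-methoxyphenyl groups must pick one face of the reacting carbon. Constitutional selectivity needs no control because both ortho positions carry prenyl and both closures give the same skeleton, the low temperature should keep the uncatalysed Claisen background and ionization of the tertiary propargylic C–O bond negligible, and the quaternary carbon of the product cannot epimerize.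

**Compound list**

1 | phloroglucinol (benzene-1,3,5-triol) | Oc1cc(O)cc(O)c1 | starting material
2 | isovaleryl chloride (3-methylbutanoyl chloride) | CC(C)CC(Cl)=O | starting material
3 | phlorisovalerophenone, 3-methyl-1-(2,4,6-trihydroxyphenyl)butan-1-one | CC(C)CC(=O)c1c(O)cc(O)cc1O | intermediate
4 | prenyl bromide (1-bromo-3-methylbut-2-ene) | CC(C)=CCBr | starting material
5 | mono-C-prenyl phlorisovalerophenone, 3-methyl-1-[2,4,6-trihydroxy-3-(3-methylbut-2-enyl)phenyl]butan-1-one | CC(C)CC(=O)c1c(O)cc(O)c(CC=C(C)C)c1O | intermediate (not isolated)
6 | deoxyhumulone, 3-methyl-1-[2,4,6-trihydroxy-3,5-bis(3-methylbut-2-enyl)phenyl]butan-1-one | CC(C)CC(=O)c1c(O)c(CC=C(C)C)c(O)c(CC=C(C)C)c1O | intermediate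
7 | 3-chloro-3-methylbut-1-yne | CC(C)(Cl)C#C | starting material
8 | 1-[2,6-dihydroxy-4-(2-methylbut-3-yn-2-yloxy)-3,5-bis(3-methylbut-2-enyl)phenyl]-3-methylbutan-1-one (4-O-dimethylpropargyl deoxyhumulone) | CC(C)CC(=O)c1c(O)c(CC=C(C)C)c(OC(C)(C)C#C)c(CC=C(C)C)c1O | intermediate
9 | (4aR)-7-hydroxy-2,2-dimethyl-6-(3-methylbutanoyl)-4a,8-bis(3-methylbut-2-enyl)-2H-chromen-5(4aH)-one (CNP0111062.1) | CC(C)=CCC1=C2OC(C)(C)C=C[C@@]2(CC=C(C)C)C(=O)C(C(=O)CC(C)C)=C1O | target

**Step count**

Total steps: 4. Longest linear sequence: 4 steps (1 → 3 → 6 → 8 → 9).

**Steps most likely to fail, with fallbacks**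

Step 4 (proposed new method). The chiral gold complex may discriminate poorly between the two enantiotopic faces of each ortho carbon, or the gold/silver may ionize the tertiary propargylic C–O bond before C–C bond formation. The fallback sets out from 8 and separates bond formation, ring closure and stereocontrol, each by a known reaction type.
- Heating 8 in toluene or xylene should bring about the aromatic propargyl Claisen rearrangement onto a blocked ortho position and give the racemic allenyl dienone, in its enol form 3,5-dihydroxy-2-(3-methylbutanoyl)-6-(3-methylbuta-1,2-dienyl)-4,6-bis(3-methylbut-2-enyl)cyclohexa-2,4-dien-1-one F1.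
- The enol hydroxyl of F1 next to the quaternary carbon is a β-hydroxyallene, so an achiral silver(I) or gold(I) salt (AgNO3, or Ph3PAuCl/AgOTf) should close it 6-endo at the dimethyl terminus to the racemic chromenone F2.
- Preparative chromatography on a chiral stationary phase (amylose tris(3,5-dimethylphenylcarbamate)) should then separate F2 into 9 and the (4aS)-enantiomer F3.
- The detour comes back to the route at 9.

Step 3. The 4-oxygen is flanked by two prenyl groups and may react slowly, so that alkylation at the 2- or 6-oxygen or at ring carbon competes, or the electron-rich triol is oxidized under the basic copper conditions. The fallback sets out from 3 and changes the order of events.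
- The same copper-catalysed etherification is run on 3, whose 4-hydroxyl is unhindered and the most acidic, to give 1-[2,6-dihydroxy-4-(2-methylbut-3-yn-2-yloxy)phenyl]-3-methylbutan-1-one F4.
- F4 is then C-prenylated twice with prenyl bromide 4 in cold aqueous KOH at its two remaining ring carbons, through the mono-prenyl compound 1-[2,6-dihydroxy-4-(2-methylbut-3-yn-2-yloxy)-3-(3-methylbut-2-enyl)phenyl]-3-methylbutan-1-one F5; the base-stable propargylic ether and terminal alkyne should survive.
- The detour comes back to the route at 8.

Step 2. The phenolate alkylation may run on to the trialkylated dienone or go partly through oxygen, leaving too little of the 3,5-dialkylated triol. The fallback sets out from 3 and replaces phenolate alkylation by electrophilic aromatic substitution.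
- Compound 3 is treated with 2-methylbut-3-en-2-ol and a substoichiometric amount of BF3·OEt2 in dioxane at room temperature.
- The prenyl cation attacks only ring carbon and cannot dearomatize a neutral triol, so the reaction should stop at C-prenyl products; material stopped at 5 is recycled.
- The detour makes no compound outside the list (F0) and comes back to the route at 6.

**Further compounds**

F1 | step 4 | racemic 3,5-dihydroxy-2-(3-methylbutanoyl)-6-(3-methylbuta-1,2-dienyl)-4,6-bis(3-methylbut-2-enyl)cyclohexa-2,4-dien-1-one | CC(C)=CCC1=C(O)C(CC=C(C)C)(C=C=C(C)C)C(=O)C(C(=O)CC(C)C)=C1O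
F2 | step 4 | racemic 7-hydroxy-2,2-dimethyl-6-(3-methylbutanoyl)-4a,8-bis(3-methylbut-2-enyl)-2H-chromen-5(4aH)-one | CC(C)=CCC1=C2OC(C)(C)C=CC2(CC=C(C)C)C(=O)C(C(=O)CC(C)C)=C1O
F3 | step 4 | (4aS)-7-hydroxy-2,2-dimethyl-6-(3-methylbutanoyl)-4a,8-bis(3-methylbut-2-enyl)-2H-chromen-5(4aH)-one | CC(C)=CCC1=C2OC(C)(C)C=C[C@]2(CC=C(C)C)C(=O)C(C(=O)CC(C)C)=C1O
F4 | step 3 | 1-[2,6-dihydroxy-4-(2-methylbut-3-yn-2-yloxy)phenyl]-3-methylbutan-1-one | CC(C)CC(=O)c1c(O)cc(OC(C)(C)C#C)cc1O
F5 | step 3 | 1-[2,6-dihydroxy-4-(2-methylbut-3-yn-2-yloxy)-3-(3-methylbut-2-enyl)phenyl]-3-methylbutan-1-one | CC(C)CC(=O)c1c(O)cc(OC(C)(C)C#C)c(CC=C(C)C)c1O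
F0 | step 2 | none | none
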